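**Retrosynthetic overview**

- The strategy rests on the only ring, the cyclopropane C5–C6–C7. C6 is a lone CH2 bridging the chain carbons C5 and C7 trans, so the ring is the formal adduct of one methylene unit and an (E)-C5=C7 olefin, as in a one-carbon transfer from S-adenosylmethionine. It is made by ligand-controlled methylene transfer to the (E)-allylic alcohol carrying its hydroxyl on C4.
- The allylic alcohol comes from the (R)-Roche ester (C7–C8–C9, fixing C8) by silylation, partial reduction, Horner–Wadsworth–Emmons olefination (C5, C4) and reduction.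
- After ring formation, C1–C3 are added to C4 by Wittig olefination with a three-carbon acetal ylide, diimide reduction and oxidation to the methyl ester. C9 is then converted into the (E)-vinyl iodide (Takai).
- The C10–C11 bond of the (9E,11E)-diene is closed by Negishi coupling with the C11–C19 alkenylzinc, made by syn-methylalumination of a terminal alkyne derived from (S)-citronellal (C16). The C18≡C19 alkyne travels as its triisopropylsilyl derivative and is bromodesilylated last.

Key step: step 5

Remark on the chemistry: olefin 12 is drawn as the Z isomer expected from the unstabilised ylide; its geometry is immaterial because step 8 saturates that bond.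

**Main line (C1–C10)**

Step 1
Reactants: 1 methyl (R)-3-hydroxy-2-methylpropanoate
Product: 2 methyl (2R)-3-(tert-butyldiphenylsilyloxy)-2-methylpropanoate
Conditions: TBDPSCl, imidazole, CH2Cl2, 0 °C → rt
Reagents that add atoms: tert-butyl(chloro)diphenylsilane, CC(C)(C)[Si](Cl)(c1ccccc1)c1ccccc1
Why: Imidazole-promoted silyl ether formation at the unhindered primary hydroxyl should give a robust C9–O protecting group without touching the C8 centre.

Step 2
Reactants: 2 methyl (2R)-3-(tert-butyldiphenylsilyloxy)-2-methylpropanoate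
Product: 3 (2R)-3-(tert-butyldiphenylsilyloxy)-2-methylpropanal
Conditions: i-Bu2AlH (1.05 equiv), CH2Cl2, −78 °C; MeOH, then aq. potassium sodium tartrate; used crude
Reagents that add atoms: none
Why: Partial hydride reduction of the ester stops at the aluminium hemiacetal, which is stable at −78 °C and collapses to the aldehyde only on work-up; the crude aldehyde is used at once so that C8 is not epimerised.

Step 3
Reactants: 3 (2R)-3-(tert-butyldiphenylsilyloxy)-2-methylpropanal; 4 triethyl phosphonoacetate
Product: 5 ethyl (2E,4S)-5-(tert-butyldiphenylsilyloxy)-4-methylpent-2-enoate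
Conditions: 4, NaH, THF, 0 °C; then 3, −78 → 0 °C
Reagents that add atoms: triethyl phosphonoacetate (4), CCOC(=O)CP(=O)(OCC)OCC
Why: Horner–Wadsworth–Emmons olefination with the stabilised phosphonate anion should give the E-enoate (C7=C5), and cold addition of the aldehyde to the preformed anion protects the C8 centre.

Step 4
Reactants: 5 ethyl (2E,4S)-5-(tert-butyldiphenylsilyloxy)-4-methylpent-2-enoate
Product: 6 (2E,4S)-5-(tert-butyldiphenylsilyloxy)-4-methylpent-2-en-1-ol
Conditions: i-Bu2AlH (2.3 equiv), CH2Cl2, −78 °C; aq. potassium sodium tartrate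
Reagents that add atoms: none
Why: 1,2-Reduction of the enoate with the aluminium hydride should give the (E)-allylic alcohol without conjugate reduction or loss of olefin geometry.

Step 5
Reactants: 6 (2E,4S)-5-(tert-butyldiphenylsilyloxy)-4-methylpent-2-en-1-ol; 7 diiodomethane
Product: 9 [(1R,2S)-2-[(2S)-1-(tert-butyldiphenylsilyloxy)propan-2-yl]cyclopropyl]methanol, via iodomethylzinc alkoxide 8 (not isolated)
Conditions: Et2Zn (2.2 equiv), 7 (4.4 equiv), DME, CH2Cl2, −15 °C; then 6 and (4S,5S)-2-butyl-N,N,N′,N′-tetramethyl-1,3,2-dioxaborolane-4,5-dicarboxamide (1.2 equiv), −15 °C → rt; aq. NH4Cl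
Reagents that add atoms: diiodomethane (7), ICI
Why: Directed asymmetric Simmons–Smith cyclopropanation: Zn(CH2I)2 converts the hydroxyl of 6 into the iodomethylzinc alkoxide 8, whose oxygen binds the boron of the dioxaborolane as a boronate while an amide carbonyl and the alkoxide hold a second zinc carbenoid over one face of the C5=C7 olefin. CH2 is then delivered in a concerted butterfly-type [2+1] transfer that forms C5–C6 and C6–C7 together, so the three-membered ring closes by intermolecular suprafacial methylene addition to the olefin and the E geometry is copied into the trans C5/C7 relationship. The absolute configuration at C5 and C7 is set by the ligand: the (4S,5S) ligand is the enantiomer of the one known to give (1S,2S)-2-arylcyclopropylmethanols from E-allylic alcohols, and should therefore give the face topology of 9 (the S descriptor at C7 arises only from substituent priorities). C8 is not touched. The step needs reagent-controlled facial selectivity, which is secured by the free primary allylic hydroxyl as the only good zinc-binding site, since the bulky silyl ether at C9 coordinates poorly and the C8 methyl centre exerts only a weak bias of its own. The closest known reaction type is the dioxaborolane-mediated enantioselective cyclopropanation of E-disubstituted allylic alcohols with Zn(CH2I)2.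

Step 6
Reactants: 9 [(1R,2S)-2-[(2S)-1-(tert-butyldiphenylsilyloxy)propan-2-yl]cyclopropyl]methanol
Product: 10 (1R,2S)-2-[(2S)-1-(tert-butyldiphenylsilyloxy)propan-2-yl]cyclopropane-1-carbaldehyde
Conditions: Dess–Martin periodinane, NaHCO3, CH2Cl2, 0 °C → rt
Reagents that add atoms: none
Why: Buffered Dess–Martin oxidation of the primary alcohol should give the cyclopropanecarbaldehyde without ring opening, and the trans ring configuration is the stable one at C5.

Step 7
Reactants: 10 (1R,2S)-2-[(2S)-1-(tert-butyldiphenylsilyloxy)propan-2-yl]cyclopropane-1-carbaldehyde; 11 [2-(1,3-dioxolan-2-yl)ethyl]triphenylphosphonium bromide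
Product: 12 2-[(2Z)-3-{(1S,2R)-2-[(2S)-1-(tert-butyldiphenylsilyloxy)propan-2-yl]cyclopropyl}prop-2-en-1-yl]-1,3-dioxolane
Conditions: 11, NaN(SiMe3)2, THF, 0 °C; then 10, −78 °C → rt
Reagents that add atoms: [2-(1,3-dioxolan-2-yl)ethyl]triphenylphosphonium bromide (11), [Br-].C1COC(CC[P+](c2ccccc2)(c2ccccc2)c2ccccc2)O1
Why: Wittig olefination with the unstabilised three-carbon ylide adds C3, C2 and the masked C1 in one operation; the acetal oxygens sit on the γ-carbon of the ylide, so it cannot fragment by β-elimination.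

Step 8
Reactants: 12 2-[(2Z)-3-{(1S,2R)-2-[(2S)-1-(tert-butyldiphenylsilyloxy)propan-2-yl]cyclopropyl}prop-2-en-1-yl]-1,3-dioxolane
Product: 13 2-(3-{(1R,2R)-2-[(2S)-1-(tert-butyldiphenylsilyloxy)propan-2-yl]cyclopropyl}propyl)-1,3-dioxolane
Conditions: TsNHNH2, NaOAc, DME/H2O, reflux
Reagents that add atoms: none
Why: Diimide reduction transfers H2 to the disubstituted olefin in a concerted syn step, so the vinylcyclopropane is saturated without the ring hydrogenolysis that metal-catalysed hydrogenation could cause, and the buffered medium spares acetal and silyl ether.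

Step 9
Reactants: 13 2-(3-{(1R,2R)-2-[(2S)-1-(tert-butyldiphenylsilyloxy)propan-2-yl]cyclopropyl}propyl)-1,3-dioxolane
Product: 14 4-{(1R,2R)-2-[(2S)-1-(tert-butyldiphenylsilyloxy)propan-2-yl]cyclopropyl}butanal
Conditions: 2 M HCl, THF, rt
Reagents that add atoms: water, O
Why: Acid-catalysed acetal hydrolysis should release the C1 aldehyde, and the tert-butyldiphenylsilyl ether and the alkyl cyclopropane are stable to dilute aqueous acid at room temperature.

Step 10
Reactants: 14 4-{(1R,2R)-2-[(2S)-1-(tert-butyldiphenylsilyloxy)propan-2-yl]cyclopropyl}butanal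
Product: 15 methyl 4-{(1R,2R)-2-[(2S)-1-(tert-butyldiphenylsilyloxy)propan-2-yl]cyclopropyl}butanoate
Conditions: I2, KOH, MeOH, 0 °C
Reagents that add atoms: methanol, CO
Why: Oxidative esterification: the methyl hemiacetal formed in methanol is oxidised by hypoiodite to the methyl ester, and the short cold exposure to base should leave the silyl ether intact.

Step 11
Reactants: 15 methyl 4-{(1R,2R)-2-[(2S)-1-(tert-butyldiphenylsilyloxy)propan-2-yl]cyclopropyl}butanoate
Product: 16 methyl 4-{(1R,2R)-2-[(2S)-1-hydroxypropan-2-yl]cyclopropyl}butanoate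
Conditions: Bu4NF, AcOH, THF, 0 °C → rt
Reagents that add atoms: none
Why: Fluoride-mediated desilylation frees the C9 hydroxyl, and buffering with acetic acid protects the methyl ester from basic hydrolysis.

Step 12
Reactants: 16 methyl 4-{(1R,2R)-2-[(2S)-1-hydroxypropan-2-yl]cyclopropyl}butanoate
Product: 17 methyl 4-{(1R,2R)-2-[(2S)-1-oxopropan-2-yl]cyclopropyl}butanoate
Conditions: Dess–Martin periodinane, NaHCO3, CH2Cl2, 0 °C; used at once
Reagents that add atoms: none
Why: Buffered Dess–Martin oxidation is near-neutral, so the α-stereogenic aldehyde (C8) should be obtained without epimerisation if it is carried forward immediately.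

Step 13
Reactants: 17 methyl 4-{(1R,2R)-2-[(2S)-1-oxopropan-2-yl]cyclopropyl}butanoate
Product: 18 methyl 4-{(1R,2R)-2-[(2S,3E)-4-iodobut-3-en-2-yl]cyclopropyl}butanoate
Conditions: CHI3, CrCl2, THF/1,4-dioxane, 0 °C → rt
Reagents that add atoms: iodoform, IC(I)I
Why: Takai olefination: the geminal dichromium carbenoid generated from iodoform and divalent chromium (CrCl2) adds to the aldehyde and eliminates to the (E)-vinyl iodide (C9=C10) under non-basic conditions that tolerate the ester and the C8 centre.

**C11–C19 unit**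

Step 14
Reactants: 19 (S)-citronellal [(3S)-3,7-dimethyloct-6-enal]
Product: 20 (4S)-4,8-dimethylnon-7-en-1-yne
Conditions: dimethyl (1-diazo-2-oxopropyl)phosphonate, K2CO3, MeOH, 0 °C → rt
Reagents that add atoms: dimethyl (1-diazo-2-oxopropyl)phosphonate, COP(=O)(OC)C(=[N+]=[N-])C(C)=O
Why: Ohira–Bestmann (Seyferth–Gilbert type) homologation turns the aldehyde carbon into C18 and adds C19 as the alkyne terminus, and the C16 centre is β to the carbonyl and cannot epimerise.

Step 15
Reactants: 20 (4S)-4,8-dimethylnon-7-en-1-yne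
Product: 22 [(4S)-4,8-dimethylnon-7-en-1-yn-1-yl]tri(propan-2-yl)silane, via lithium acetylide 21 (not isolated)
Conditions: n-BuLi, THF, −78 °C; i-Pr3SiCl, −78 °C → rt
Reagents that add atoms: chlorotri(propan-2-yl)silane, CC(C)[Si](Cl)(C(C)C)C(C)C
Why: Deprotonation and C-silylation of the terminal alkyne installs a bulky silyl cap that should withstand the acetylide alkylation and shield this alkyne from carbometalation later.

Step 16
Reactants: 22 [(4S)-4,8-dimethylnon-7-en-1-yn-1-yl]tri(propan-2-yl)silane
Product: 24 (4S)-4-methyl-7-[tri(propan-2-yl)silyl]hept-6-yn-1-ol, via secondary ozonide 23 (not isolated)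
Conditions: O3, CH2Cl2, −78 °C (Sudan Red 7B indicator); then NaBH4, MeOH, −78 °C → rt
Reagents that add atoms: ozone, [O-][O+]=O
Why: Ozonolysis with reductive work-up cleaves the electron-rich trisubstituted olefin much faster than the hindered silylalkyne and gives the C13 primary alcohol directly.

Step 17
Reactants: 24 (4S)-4-methyl-7-[tri(propan-2-yl)silyl]hept-6-yn-1-ol
Product: 25 [(4S)-7-iodo-4-methylhept-1-yn-1-yl]tri(propan-2-yl)silane
Conditions: I2, PPh3, imidazole, CH2Cl2, 0 °C → rt
Reagents that add atoms: iodine, II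
Why: Appel-type iodination converts the primary alcohol into the iodide by SN2 displacement of the alkoxyphosphonium intermediate.

Step 18
Reactants: 25 [(4S)-7-iodo-4-methylhept-1-yn-1-yl]tri(propan-2-yl)silane
Product: 26 [(4S)-4-methylnona-1,8-diyn-1-yl]tri(propan-2-yl)silane
Conditions: LiC≡CH·H2NCH2CH2NH2, DMSO, 10 °C → rt
Reagents that add atoms: lithium acetylide (ethylenediamine complex), [Li]C#C
Why: SN2 alkylation of lithium acetylide by the primary iodide adds C12 and C11 as a terminal alkyne, and the triisopropylsilyl group is too hindered for attack at silicon.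

**Fragment union and end game**

Step 19
Reactants: 26 [(4S)-4-methylnona-1,8-diyn-1-yl]tri(propan-2-yl)silane; 18 methyl 4-{(1R,2R)-2-[(2S,3E)-4-iodobut-3-en-2-yl]cyclopropyl}butanoate
Product: 29 methyl 4-{(1R,2R)-2-[(2R,3E,5E,10S)-6,10-dimethyl-13-[tri(propan-2-yl)silyl]trideca-3,5-dien-12-yn-2-yl]cyclopropyl}butanoate, via alkenyldimethylalane 27 (not isolated), via alkenylzinc chloride 28 (not isolated)
Conditions: 26 (1.5 equiv), Me3Al, Cp2ZrCl2 (25 mol %), CH2Cl2, 0 °C → rt; volatiles removed in vacuo; THF, ZnCl2; then 18, Pd(PPh3)4 (5 mol %), rt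
Reagents that add atoms: trimethylaluminium, C[Al](C)C
Why: Zirconium-catalysed syn-methylalumination of the terminal alkyne places the methyl on C12 and the metal on C11 with E geometry, and after transmetalation to zinc a Negishi coupling under zerovalent palladium catalysis joins C10 to C11 with retention at both olefins, while the methyl ester is tolerated once excess Me3Al has been evaporated.

Step 20
Reactants: 29 methyl 4-{(1R,2R)-2-[(2R,3E,5E,10S)-6,10-dimethyl-13-[tri(propan-2-yl)silyl]trideca-3,5-dien-12-yn-2-yl]cyclopropyl}butanoate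
Product: 31 methyl 4-{(1R,2R)-2-[(2R,3E,5E,10S)-13-bromo-6,10-dimethyltrideca-3,5-dien-12-yn-2-yl]cyclopropyl}butanoate (CNP0299695.1), via silver acetylide 30 (not isolated)
Conditions: AgF, NBS, MeCN, rt, dark
Reagents that add atoms: N-bromosuccinimide, O=C1CCC(=O)N1Br
Why: Silver-mediated bromodesilylation: fluoride cleaves the alkynyl–silicon bond to a silver acetylide that is brominated at carbon by NBS faster than the N-bromoimide can attack the diene, giving the bromoalkyne in one operation.

**Compound list**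

1 | methyl (R)-3-hydroxy-2-methylpropanoate | COC(=O)[C@H](C)CO | starting material
2 | methyl (2R)-3-(tert-butyldiphenylsilyloxy)-2-methylpropanoate | COC(=O)[C@H](C)CO[Si](c1ccccc1)(c1ccccc1)C(C)(C)C | intermediate
3 | (2R)-3-(tert-butyldiphenylsilyloxy)-2-methylpropanal | O=C[C@H](C)CO[Si](c1ccccc1)(c1ccccc1)C(C)(C)C | intermediate
4 | triethyl phosphonoacetate | CCOC(=O)CP(=O)(OCC)OCC | starting material
5 | ethyl (2E,4S)-5-(tert-butyldiphenylsilyloxy)-4-methylpent-2-enoate | CCOC(=O)/C=C/[C@H](C)CO[Si](c1ccccc1)(c1ccccc1)C(C)(C)C | intermediate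
6 | (2E,4S)-5-(tert-butyldiphenylsilyloxy)-4-methylpent-2-en-1-ol | OC/C=C/[C@H](C)CO[Si](c1ccccc1)(c1ccccc1)C(C)(C)C | intermediate
7 | diiodomethane | ICI | starting material
8 | iodomethylzinc (2E,4S)-5-(tert-butyldiphenylsilyloxy)-4-methylpent-2-en-1-olate | IC[Zn]OC/C=C/[C@H](C)CO[Si](c1ccccc1)(c1ccccc1)C(C)(C)C | intermediate (not isolated)
9 | [(1R,2S)-2-[(2S)-1-(tert-butyldiphenylsilyloxy)propan-2-yl]cyclopropyl]methanol | OC[C@@H]1C[C@H]1[C@H](C)CO[Si](c1ccccc1)(c1ccccc1)C(C)(C)C | intermediate
10 | (1R,2S)-2-[(2S)-1-(tert-butyldiphenylsilyloxy)propan-2-yl]cyclopropane-1-carbaldehyde | O=C[C@@H]1C[C@H]1[C@H](C)CO[Si](c1ccccc1)(c1ccccc1)C(C)(C)C | intermediate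
11 | [2-(1,3-dioxolan-2-yl)ethyl]triphenylphosphonium bromide | [Br-].C1COC(CC[P+](c2ccccc2)(c2ccccc2)c2ccccc2)O1 | starting material
12 | 2-[(2Z)-3-{(1S,2R)-2-[(2S)-1-(tert-butyldiphenylsilyloxy)propan-2-yl]cyclopropyl}prop-2-en-1-yl]-1,3-dioxolane | C1COC(O1)C/C=C\[C@@H]1C[C@H]1[C@H](C)CO[Si](c1ccccc1)(c1ccccc1)C(C)(C)C | intermediate
13 | 2-(3-{(1R,2R)-2-[(2S)-1-(tert-butyldiphenylsilyloxy)propan-2-yl]cyclopropyl}propyl)-1,3-dioxolane | C1COC(O1)CCC[C@@H]1C[C@H]1[C@H](C)CO[Si](c1ccccc1)(c1ccccc1)C(C)(C)C | intermediate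
14 | 4-{(1R,2R)-2-[(2S)-1-(tert-butyldiphenylsilyloxy)propan-2-yl]cyclopropyl}butanal | O=CCCC[C@@H]1C[C@H]1[C@H](C)CO[Si](c1ccccc1)(c1ccccc1)C(C)(C)C | intermediate
15 | methyl 4-{(1R,2R)-2-[(2S)-1-(tert-butyldiphenylsilyloxy)propan-2-yl]cyclopropyl}butanoate | COC(=O)CCC[C@@H]1C[C@H]1[C@H](C)CO[Si](c1ccccc1)(c1ccccc1)C(C)(C)C | intermediate
16 | methyl 4-{(1R,2R)-2-[(2S)-1-hydroxypropan-2-yl]cyclopropyl}butanoate | COC(=O)CCC[C@@H]1C[C@H]1[C@H](C)CO | intermediate
17 | methyl 4-{(1R,2R)-2-[(2S)-1-oxopropan-2-yl]cyclopropyl}butanoate | COC(=O)CCC[C@@H]1C[C@H]1[C@H](C)C=O | intermediate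
18 | methyl 4-{(1R,2R)-2-[(2S,3E)-4-iodobut-3-en-2-yl]cyclopropyl}butanoate | COC(=O)CCC[C@@H]1C[C@H]1[C@H](C)/C=C/I | intermediate
19 | (S)-citronellal [(3S)-3,7-dimethyloct-6-enal] | CC(C)=CCC[C@H](C)CC=O | starting material
20 | (4S)-4,8-dimethylnon-7-en-1-yne | CC(C)=CCC[C@H](C)CC#C | intermediate
21 | lithium (4S)-4,8-dimethylnon-7-en-1-yn-1-ide | CC(C)=CCC[C@H](C)CC#C[Li] | intermediate (not isolated)
22 | [(4S)-4,8-dimethylnon-7-en-1-yn-1-yl]tri(propan-2-yl)silane | CC(C)=CCC[C@H](C)CC#C[Si](C(C)C)(C(C)C)C(C)C | intermediate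
23 | 3,3-dimethyl-5-{(3S)-3-methyl-6-[tri(propan-2-yl)silyl]hex-5-yn-1-yl}-1,2,4-trioxolane (secondary ozonide, both C5 epimers) | CC1(C)OOC(CC[C@H](C)CC#C[Si](C(C)C)(C(C)C)C(C)C)O1 | intermediate (not isolated)
24 | (4S)-4-methyl-7-[tri(propan-2-yl)silyl]hept-6-yn-1-ol | OCCC[C@H](C)CC#C[Si](C(C)C)(C(C)C)C(C)C | intermediate
25 | [(4S)-7-iodo-4-methylhept-1-yn-1-yl]tri(propan-2-yl)silane | ICCC[C@H](C)CC#C[Si](C(C)C)(C(C)C)C(C)C | intermediate
26 | [(4S)-4-methylnona-1,8-diyn-1-yl]tri(propan-2-yl)silane | C#CCCC[C@H](C)CC#C[Si](C(C)C)(C(C)C)C(C)C | intermediate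
27 | {(1E,6S)-2,6-dimethyl-9-[tri(propan-2-yl)silyl]non-1-en-8-yn-1-yl}dimethylalane | C[Al](C)/C=C(\C)CCC[C@H](C)CC#C[Si](C(C)C)(C(C)C)C(C)C | intermediate (not isolated)
28 | chloro{(1E,6S)-2,6-dimethyl-9-[tri(propan-2-yl)silyl]non-1-en-8-yn-1-yl}zinc | Cl[Zn]/C=C(\C)CCC[C@H](C)CC#C[Si](C(C)C)(C(C)C)C(C)C | intermediate (not isolated)
29 | methyl 4-{(1R,2R)-2-[(2R,3E,5E,10S)-6,10-dimethyl-13-[tri(propan-2-yl)silyl]trideca-3,5-dien-12-yn-2-yl]cyclopropyl}butanoate | COC(=O)CCC[C@@H]1C[C@H]1[C@H](C)/C=C/C=C(\C)CCC[C@H](C)CC#C[Si](C(C)C)(C(C)C)C(C)C | intermediate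
30 | silver acetylide of the desilylated ester (silver at C19) | COC(=O)CCC[C@@H]1C[C@H]1[C@H](C)/C=C/C=C(\C)CCC[C@H](C)CC#C[Ag] | intermediate (not isolated)
31 | methyl 4-{(1R,2R)-2-[(2R,3E,5E,10S)-13-bromo-6,10-dimethyltrideca-3,5-dien-12-yn-2-yl]cyclopropyl}butanoate (CNP0299695.1) | COC(=O)CCC[C@@H]1C[C@H]1[C@H](C)/C=C/C=C(\C)CCC[C@H](C)CC#CBr | target

**Step count**

Total: 20 steps (15 in the main line, 5 for the C11–C19 unit).
Longest linear sequence: 15 steps (steps 1–13, 19, 20).

**Steps most likely to fail**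

1. Step 5 (key step). The facial selectivity may erode if the preference of the ligand and the bias of the C8 centre oppose each other, or if excess carbenoid cyclopropanates unligated alkoxide; the ring diastereomer would then be carried along. The fallback sets out from 3 and comes back at 9, and it replaces facial control by a stereospecific ring closure.
   - Aldehyde 3 would be methylenated (Ph3P=CH2, THF) to the olefin tert-butyl{[(2S)-2-methylbut-3-en-1-yl]oxy}diphenylsilane F1.
   - Epoxidation with mCPBA should give the oxirane (2S)-2-[(2R)-1-(tert-butyldiphenylsilyloxy)propan-2-yl]oxirane F2 together with its epimer (2R)-2-[(2R)-1-(tert-butyldiphenylsilyloxy)propan-2-yl]oxirane F3.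
   - Hydrolytic kinetic resolution would use the (S,S) enantiomer of N,N′-bis(3,5-di-tert-butylsalicylidene)-1,2-cyclohexanediaminocobalt acetate (trivalent cobalt) with 0.55 equiv H2O. This is the enantiomer that leaves (S)-configured alkyl oxiranes unreacted, so it should open F3 to the diol (2R,3R)-4-(tert-butyldiphenylsilyloxy)-3-methylbutane-1,2-diol F4 and leave F2.
   - Heating F2 with the sodium salt of 4 (NaH, toluene, 110 °C; Wadsworth–Emmons cyclopropanation) should give ethyl (1R,2S)-2-[(2S)-1-(tert-butyldiphenylsilyloxy)propan-2-yl]cyclopropane-1-carboxylate F5. The phosphonate carbanion opens the oxirane at its CH2 (C6), the phosphoryl group migrates to the alkoxide, and the ester enolate displaces phosphate at C7 with inversion. C7 thus comes from the resolved epoxide and C5 from the trans preference of the closure.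
   - Reduction of F5 with i-Bu2AlH rejoins the route at 9.

2. Step 19. Transfer of the hindered trisubstituted alkenyl group from aluminium through zinc to palladium may be slow, residual methylmetal species may methylate 18, or the silylalkyne may be partly carbometalated. The fallback sets out from 26 and 17 and comes back at 29, using a Suzuki–Miyaura coupling with reversed polarity.
   - Methylalumination of 26 followed by iodinolysis (Me3Al, Cp2ZrCl2; then I2, THF, −30 °C) would give [(4S,8E)-9-iodo-4,8-dimethylnon-8-en-1-yn-1-yl]tri(propan-2-yl)silane F6, which can be purified.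
   - Aldehyde 17 would be converted with Cl2CHB(pin), CrCl2 and LiI (boron variant of the Takai olefination) into methyl 4-{(1R,2R)-2-[(2R,3E)-4-(4,4,5,5-tetramethyl-1,3,2-dioxaborolan-2-yl)but-3-en-2-yl]cyclopropyl}butanoate F7.
   - Coupling of F6 and F7 (Pd(PPh3)4, aq. K3PO4, THF, rt) should give 29.

3. Step 20. Electrophilic bromine may attack the electron-rich diene, or fluoride may cleave the hindered silyl group incompletely. The fallback sets out from 29 and comes back at 31, and it avoids both silver and N-bromoimide.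
   - Desilylation with Bu4NF (THF, 0 °C) would give methyl 4-{(1R,2R)-2-[(2R,3E,5E,10S)-6,10-dimethyltrideca-3,5-dien-12-yn-2-yl]cyclopropyl}butanoate F8.
   - F8 would be brominated with CBr4 and a catalytic amount of Bu4NF (THF, rt). Here the acetylide takes bromine from CBr4 by halophilic transfer, a reagent that does not add to olefins, to give 31.

**Further compounds**

F1 | step 5 | tert-butyl{[(2S)-2-methylbut-3-en-1-yl]oxy}diphenylsilane | C=C[C@H](C)CO[Si](c1ccccc1)(c1ccccc1)C(C)(C)C
F2 | step 5 | (2S)-2-[(2R)-1-(tert-butyldiphenylsilyloxy)propan-2-yl]oxirane | C1[C@@H](O1)[C@H](C)CO[Si](c1ccccc1)(c1ccccc1)C(C)(C)C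
F3 | step 5 | (2R)-2-[(2R)-1-(tert-butyldiphenylsilyloxy)propan-2-yl]oxirane | C1[C@H](O1)[C@H](C)CO[Si](c1ccccc1)(c1ccccc1)C(C)(C)C
F4 | step 5 | (2R,3R)-4-(tert-butyldiphenylsilyloxy)-3-methylbutane-1,2-diol | OC[C@H](O)[C@H](C)CO[Si](c1ccccc1)(c1ccccc1)C(C)(C)C
F5 | step 5 | ethyl (1R,2S)-2-[(2S)-1-(tert-butyldiphenylsilyloxy)propan-2-yl]cyclopropane-1-carboxylate | CCOC(=O)[C@@H]1C[C@H]1[C@H](C)CO[Si](c1ccccc1)(c1ccccc1)C(C)(C)C
F6 | step 19 | [(4S,8E)-9-iodo-4,8-dimethylnon-8-en-1-yn-1-yl]tri(propan-2-yl)silane | I/C=C(\C)CCC[C@H](C)CC#C[Si](C(C)C)(C(C)C)C(C)C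
F7 | step 19 | methyl 4-{(1R,2R)-2-[(2R,3E)-4-(4,4,5,5-tetramethyl-1,3,2-dioxaborolan-2-yl)but-3-en-2-yl]cyclopropyl}butanoate | COC(=O)CCC[C@@H]1C[C@H]1[C@H](C)/C=C/B1OC(C)(C)C(C)(C)O1
F8 | step 20 | methyl 4-{(1R,2R)-2-[(2R,3E,5E,10S)-6,10-dimethyltrideca-3,5-dien-12-yn-2-yl]cyclopropyl}butanoate | COC(=O)CCC[C@@H]1C[C@H]1[C@H](C)/C=C/C=C(\C)CCC[C@H](C)CC#C
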